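**Retrosynthetic overview**

- The target is reached from its tri-O-benzyl flavanone by BCl3 debenzylation, and that ketone from a (2S)-chroman-4-ol by oxidation at C4.
- Ring C is disconnected at the C8a–O1 bond. The strategy rests on the fact that O1 sits on C8a of ring A, between C8 (pyronylmethyl) and C4a (the C4 keto chain). A bromine on that carbon from the first step makes the two flanking positions distinguishable, and the C2 hydroxyl later displaces it under copper catalysis.
- The (3S)-1,3-diol aryl bromide comes from an aldol addition of acetophenone enolate to the aryl aldehyde, then a catalyst-controlled transfer hydrogenation that sets C2.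
- The aldehyde comes from 1-bromo-3,5-bis(benzyloxy)benzene by two successive formylations ortho to bromine; between them the first aldehyde reductively alkylates C3 of the pyrone, which is then O-benzylated.
- Ring order: the pyrone ring is built first (silyl enol ether of 3-pentanone plus malonyl dichloride), ring A is purchased, ring C is closed last.

Key step: step 9

**Remarks on the chemistry**

- The carbinol carbon that becomes C4 is formed without control in step 7 and carried as both epimers until it is oxidised in step 10.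
- Enol ether 5 is used as a mixture of double-bond isomers.
- Compound 1 is taken as a catalogue compound.

**Route**

Step 1
Reactants: 1 1-bromo-3,5-bis(benzyloxy)benzene
Product: 3 2-bromo-4,6-bis(benzyloxy)benzaldehyde, via aryl iminium chloride 2 (not isolated)
Conditions: POCl3, DMF, 0 to 80 °C; then ice/H2O
Reagents that add atoms: N,N-dimethylformamide, CN(C)C=O (formyl carbon); water, O (carbonyl oxygen)
Why: Vilsmeier–Haack formylation, in which the chloroiminium ion should attack the position para to one benzyloxy group and ortho to the other (next to bromine) rather than the more crowded site between the two ethers, as is established for 1-bromo-3,5-dialkoxybenzenes.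

Step 2
Reactants: 4 3-pentanone
Product: 5 3-(trimethylsilyloxy)pent-2-ene (E/Z mixture)
Conditions: TMSOTf, Et3N, CH2Cl2, 0 °C
Reagents that add atoms: trimethylsilyl trifluoromethanesulfonate, C[Si](C)(C)OS(=O)(=O)C(F)(F)F
Why: Soft enolisation and O-silylation of a symmetrical ketone, so no regiochemical question arises and the enol ether geometry has no consequence for step 3.

Step 3
Reactants: 5 3-(trimethylsilyloxy)pent-2-ene; 6 malonyl dichloride
Product: 8 6-ethyl-4-hydroxy-5-methyl-2H-pyran-2-one, via 4-methyl-3,5-dioxoheptanoyl chloride 7 (not isolated)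
Conditions: Et2O, −78 °C to rt
Reagents that add atoms: none
Why: Known pyrone synthesis from silyl enol ethers and malonyl dichloride, in which C-acylation by one acid chloride is followed by O-acylation of the resulting enol by the second, placing ethyl at C6 and methyl at C5 of the 4-hydroxy-2-pyrone.

Step 4
Reactants: 3 2-bromo-4,6-bis(benzyloxy)benzaldehyde; 8 6-ethyl-4-hydroxy-5-methyl-2H-pyran-2-one
Product: 10 3-[2-bromo-4,6-bis(benzyloxy)benzyl]-6-ethyl-4-hydroxy-5-methyl-2H-pyran-2-one, via 3-arylidenepyran-2,4-dione 9 (not isolated)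
Conditions: Hantzsch ester (diethyl 2,6-dimethyl-1,4-dihydropyridine-3,5-dicarboxylate), L-proline (20 mol%), CH2Cl2, 25 °C
Reagents that add atoms: none
Why: Organocatalytic three-component reductive alkylation, in which proline-catalysed Knoevenagel condensation at C3 of the pyrone is followed by conjugate hydride transfer from the Hantzsch ester, which should reduce the alkylidene before a second pyrone can add to it.

Step 5
Reactants: 10 3-[2-bromo-4,6-bis(benzyloxy)benzyl]-6-ethyl-4-hydroxy-5-methyl-2H-pyran-2-one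
Product: 11 4-(benzyloxy)-3-[2-bromo-4,6-bis(benzyloxy)benzyl]-6-ethyl-5-methyl-2H-pyran-2-one
Conditions: BnBr, K2CO3, DMF, 25 °C
Reagents that add atoms: benzyl bromide, BrCc1ccccc1
Why: Williamson O-alkylation of the acidic vinylogous carboxylic acid masks the pyrone hydroxyl against the chloroiminium ion, the enolate and the copper step, and any 2-O-benzyl regioisomer would be debenzylated to the same pyrone in step 11.

Step 6
Reactants: 11 4-(benzyloxy)-3-[2-bromo-4,6-bis(benzyloxy)benzyl]-6-ethyl-5-methyl-2H-pyran-2-one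
Product: 13 4,6-bis(benzyloxy)-2-bromo-3-[(4-benzyloxy-6-ethyl-5-methyl-2-oxo-2H-pyran-3-yl)methyl]benzaldehyde, via aryl iminium chloride 12 (not isolated)
Conditions: POCl3, DMF, 0 to 70 °C; then ice/H2O
Reagents that add atoms: N,N-dimethylformamide, CN(C)C=O (formyl carbon); water, O (carbonyl oxygen)
Why: Second Vilsmeier–Haack formylation at the remaining position para to a benzyloxy group and ortho to bromine, since the site between the two ethers is shielded by the benzyl arm that the neighbouring pyronylmethyl group pushes toward it and the fully substituted, electron-poor benzyloxypyrone offers no site to the electrophile.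

Step 7
Reactants: 13 4,6-bis(benzyloxy)-2-bromo-3-[(4-benzyloxy-6-ethyl-5-methyl-2-oxo-2H-pyran-3-yl)methyl]benzaldehyde; 14 acetophenone
Product: 16 3-{4,6-bis(benzyloxy)-2-bromo-3-[(4-benzyloxy-6-ethyl-5-methyl-2-oxo-2H-pyran-3-yl)methyl]phenyl}-3-hydroxy-1-phenylpropan-1-one (racemic carbinol), via lithium 1-phenylethenolate 15 (not isolated)
Conditions: LiN(iPr)2 (slightly less than 1 equiv relative to 14), THF, −78 °C; then 13, −78 °C; AcOH quench at −78 °C
Reagents that add atoms: none
Why: Directed aldol addition of a preformed lithium enolate to a non-enolisable aldehyde, with a cold acidic quench to prevent retro-aldol and dehydration; the new carbinol centre is deliberately left uncontrolled because it is oxidised in step 10.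

Step 8
Reactants: 16 3-{4,6-bis(benzyloxy)-2-bromo-3-[(4-benzyloxy-6-ethyl-5-methyl-2-oxo-2H-pyran-3-yl)methyl]phenyl}-3-hydroxy-1-phenylpropan-1-one
Product: 17 (3S)-1-{4,6-bis(benzyloxy)-2-bromo-3-[(4-benzyloxy-6-ethyl-5-methyl-2-oxo-2H-pyran-3-yl)methyl]phenyl}-3-phenylpropane-1,3-diol (both C1 epimers)
Conditions: RuCl(p-cymene)[(S,S)-TsDPEN] (2 mol%), HCO2H/Et3N (1:1), DMF, 30 °C
Reagents that add atoms: none
Why: Noyori asymmetric transfer hydrogenation, in which the (S,S)-TsDPEN ruthenium hydride reduces the phenyl ketone by an outer-sphere, catalyst-controlled pathway with the same facial sense as acetophenone to (S)-1-phenylethanol (hydride to the Re face), so C3 should be set as S in both C1 epimers, as in the second stage of known 1,3-diaryl-1,3-diketone reductions.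

Step 9
Reactants: 17 (3S)-1-{4,6-bis(benzyloxy)-2-bromo-3-[(4-benzyloxy-6-ethyl-5-methyl-2-oxo-2H-pyran-3-yl)methyl]phenyl}-3-phenylpropane-1,3-diol
Product: 18 (2S)-5,7-bis(benzyloxy)-8-[(4-benzyloxy-6-ethyl-5-methyl-2-oxo-2H-pyran-3-yl)methyl]-2-phenylchroman-4-ol (both C4 epimers)
Conditions: CuI (10 mol%), 3,4,7,8-tetramethyl-1,10-phenanthroline (20 mol%), Cs2CO3 (2 equiv), toluene, 110 °C, argon
Reagents that add atoms: none
Why: Cs2CO3 deprotonates the C2 carbinol, the alkoxide binds the phenanthroline complex of monovalent copper, the hindered C8a–Br bond adds to give an aryl(alkoxo) trivalent-copper species, and C–O reductive elimination forms the C8a–O1 bond. The closest known reaction is the Ullmann-type copper-catalysed O-arylation of aliphatic alcohols by aryl bromides with this ligand, used intramolecularly on 3-(2-bromoaryl)propan-1-ols to make 2-substituted chromans. Ring C closes as a six-membered ring by attack of the C2 oxygen on C8a of ring A, through a seven-membered aryl–copper–alkoxide metallacycle. No stereocentre is created, and because the C2–O bond is never broken the S configuration from step 8 is carried over with retention. The step needs arylation of the C2 hydroxyl and not the C4 hydroxyl, which ring size secures because arylation of the C4 oxygen would give a four-membered benzoxete. Intramolecularity offsets the two ortho substituents on the bromide, and the carbonate base is too weak to racemise the benzylic carbinol.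

Step 10
Reactants: 18 (2S)-5,7-bis(benzyloxy)-8-[(4-benzyloxy-6-ethyl-5-methyl-2-oxo-2H-pyran-3-yl)methyl]-2-phenylchroman-4-ol
Product: 19 (2S)-5,7-bis(benzyloxy)-8-[(4-benzyloxy-6-ethyl-5-methyl-2-oxo-2H-pyran-3-yl)methyl]-2-phenylchroman-4-one
Conditions: Dess–Martin periodinane, NaHCO3, CH2Cl2, 0 °C to rt
Reagents that add atoms: none
Why: Dess–Martin oxidation of the benzylic C4 carbinol converges both epimers on the flavanone under buffered conditions that should leave C2, the benzyl ethers and the pyrone untouched.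

Step 11
Reactants: 19 (2S)-5,7-bis(benzyloxy)-8-[(4-benzyloxy-6-ethyl-5-methyl-2-oxo-2H-pyran-3-yl)methyl]-2-phenylchroman-4-one
Product: 20 (2S)-8-[(6-ethyl-4-hydroxy-5-methyl-2-oxo-2H-pyran-3-yl)methyl]-5,7-dihydroxy-2-phenylchroman-4-one (CNP0326321.1)
Conditions: BCl3 (excess), pentamethylbenzene, CH2Cl2, −78 °C; then H2O
Reagents that add atoms: none
Why: Lewis-acid debenzylation with BCl3 and pentamethylbenzene as a non-coordinating benzyl cation scavenger should cleave the two aryl benzyl ethers and the pyrone benzyl ether at low temperature without opening ring C or reducing anything.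

**Compound list**

1 | 1-bromo-3,5-bis(benzyloxy)benzene | Brc1cc(OCc2ccccc2)cc(OCc2ccccc2)c1 | starting material
2 | [2-bromo-4,6-bis(benzyloxy)phenyl]methylidene(dimethyl)ammonium chloride | C[N+](C)=Cc1c(Br)cc(OCc2ccccc2)cc1OCc1ccccc1.[Cl-] | intermediate (not isolated)
3 | 2-bromo-4,6-bis(benzyloxy)benzaldehyde | O=Cc1c(Br)cc(OCc2ccccc2)cc1OCc1ccccc1 | intermediate
4 | 3-pentanone | CCC(=O)CC | starting material
5 | 3-(trimethylsilyloxy)pent-2-ene (E/Z mixture) | CC=C(CC)O[Si](C)(C)C | intermediate
6 | malonyl dichloride | O=C(Cl)CC(=O)Cl | starting material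
7 | 4-methyl-3,5-dioxoheptanoyl chloride | CCC(=O)C(C)C(=O)CC(=O)Cl | intermediate (not isolated)
8 | 6-ethyl-4-hydroxy-5-methyl-2H-pyran-2-one | CCc1oc(=O)cc(O)c1C | intermediate
9 | 3-[2-bromo-4,6-bis(benzyloxy)benzylidene]-6-ethyl-5-methyl-2H-pyran-2,4(3H)-dione | CCC1=C(C)C(=O)C(=Cc2c(Br)cc(OCc3ccccc3)cc2OCc2ccccc2)C(=O)O1 | intermediate (not isolated)
10 | 3-[2-bromo-4,6-bis(benzyloxy)benzyl]-6-ethyl-4-hydroxy-5-methyl-2H-pyran-2-one | CCc1oc(=O)c(Cc2c(Br)cc(OCc3ccccc3)cc2OCc2ccccc2)c(O)c1C | intermediate
11 | 4-(benzyloxy)-3-[2-bromo-4,6-bis(benzyloxy)benzyl]-6-ethyl-5-methyl-2H-pyran-2-one | CCc1oc(=O)c(Cc2c(Br)cc(OCc3ccccc3)cc2OCc2ccccc2)c(OCc2ccccc2)c1C | intermediate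
12 | {4,6-bis(benzyloxy)-2-bromo-3-[(4-benzyloxy-6-ethyl-5-methyl-2-oxo-2H-pyran-3-yl)methyl]phenyl}methylidene(dimethyl)ammonium chloride | CCc1oc(=O)c(Cc2c(OCc3ccccc3)cc(OCc3ccccc3)c(C=[N+](C)C)c2Br)c(OCc2ccccc2)c1C.[Cl-] | intermediate (not isolated)
13 | 4,6-bis(benzyloxy)-2-bromo-3-[(4-benzyloxy-6-ethyl-5-methyl-2-oxo-2H-pyran-3-yl)methyl]benzaldehyde | CCc1oc(=O)c(Cc2c(OCc3ccccc3)cc(OCc3ccccc3)c(C=O)c2Br)c(OCc2ccccc2)c1C | intermediate
14 | acetophenone | CC(=O)c1ccccc1 | starting material
15 | lithium 1-phenylethenolate | [Li]OC(=C)c1ccccc1 | intermediate (not isolated)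
16 | 3-{4,6-bis(benzyloxy)-2-bromo-3-[(4-benzyloxy-6-ethyl-5-methyl-2-oxo-2H-pyran-3-yl)methyl]phenyl}-3-hydroxy-1-phenylpropan-1-one (racemic carbinol) | CCc1oc(=O)c(Cc2c(OCc3ccccc3)cc(OCc3ccccc3)c(C(O)CC(=O)c3ccccc3)c2Br)c(OCc2ccccc2)c1C | intermediate
17 | (3S)-1-{4,6-bis(benzyloxy)-2-bromo-3-[(4-benzyloxy-6-ethyl-5-methyl-2-oxo-2H-pyran-3-yl)methyl]phenyl}-3-phenylpropane-1,3-diol (both C1 epimers) | CCc1oc(=O)c(Cc2c(OCc3ccccc3)cc(OCc3ccccc3)c(C(O)C[C@H](O)c3ccccc3)c2Br)c(OCc2ccccc2)c1C | intermediate (key-step precursor)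
18 | (2S)-5,7-bis(benzyloxy)-8-[(4-benzyloxy-6-ethyl-5-methyl-2-oxo-2H-pyran-3-yl)methyl]-2-phenylchroman-4-ol (both C4 epimers) | CCc1oc(=O)c(Cc2c(OCc3ccccc3)cc(OCc3ccccc3)c3c2O[C@H](c2ccccc2)CC3O)c(OCc2ccccc2)c1C | intermediate (key-step product)
19 | (2S)-5,7-bis(benzyloxy)-8-[(4-benzyloxy-6-ethyl-5-methyl-2-oxo-2H-pyran-3-yl)methyl]-2-phenylchroman-4-one | CCc1oc(=O)c(Cc2c(OCc3ccccc3)cc(OCc3ccccc3)c3c2O[C@H](c2ccccc2)CC3=O)c(OCc2ccccc2)c1C | intermediate
20 | (2S)-8-[(6-ethyl-4-hydroxy-5-methyl-2-oxo-2H-pyran-3-yl)methyl]-5,7-dihydroxy-2-phenylchroman-4-one | CCc1oc(=O)c(Cc2c(O)cc(O)c3c2O[C@H](c2ccccc2)CC3=O)c(O)c1C | target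

**Step count**

Total: 11 steps. Longest linear sequence: 10 steps (steps 2 to 11, from 3-pentanone); the aryl bromide branch joins at step 4 after one step.

**Steps most likely to fail**

1. Step 9. Activation of the C–Br bond between two ortho substituents may be slow. Hydride transfer from the neighbouring C4 alkoxide to copper could then lead to reductive loss of bromine, or prolonged heating with base could degrade the diol. The fallback masks the C4 oxygen and changes the metal. It sets out from aldol adduct 16, which is silylated (TBSOTf, 2,6-lutidine, CH2Cl2, −78 °C) to the 3-(tert-butyldimethylsilyloxy) ketone F1. The transfer hydrogenation of step 8 then gives the (S)-configured mono-alcohol F2. Palladium-catalysed intramolecular etherification (Pd(OAc)2, 2-(di-tert-butylphosphino)-1,1'-binaphthyl, Cs2CO3, toluene, 80 °C; oxidative addition of the bromide to zerovalent palladium, then C–O reductive elimination) would close ring C to the 4-silyloxy chroman F3. Desilylation with TBAF/AcOH in THF returns to the route at 18.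

2. Step 6. The chloroiminium ion may attack between the two benzyloxy groups instead of next to bromine, or the hot acidic medium may strip the benzyl group from the pyrone oxygen before the hindered arene reacts. The fallback replaces electrophilic formylation by halogenation, cross-coupling and oxidative cleavage. It sets out from 11, which is iodinated under mild conditions (N-iodosuccinimide, catalytic TFA, MeCN, 0 °C) to the 2-bromo-3-iodoarene F4. A Suzuki–Miyaura coupling selective for the C–I bond (potassium vinyltrifluoroborate, PdCl2(dppf), Cs2CO3, THF/H2O, 60 °C) gives the styrene F5. Lemieux–Johnson cleavage (catalytic OsO4, NaIO4, 2,6-lutidine, dioxane/H2O) returns to the route at 13.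

3. Step 4. Condensation of the doubly ortho-substituted, electron-rich aldehyde may be slow, so that a second pyrone adds to the alkylidene before hydride transfer, or conversion stalls. The fallback forms the same C–C bond by cationic benzylation. It sets out from 3, which is reduced (NaBH4, THF/MeOH, 0 °C) to 2-bromo-4,6-bis(benzyloxy)benzyl alcohol F6. Acid-catalysed dehydrative C-benzylation of an excess of pyrone 8 (catalytic TsOH, 1,2-dichloroethane, 50 °C), through the alkoxy-stabilised benzyl cation attacking C3, returns to the route at 10.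

**Further compounds**

F1 | step 9 | 3-{4,6-bis(benzyloxy)-2-bromo-3-[(4-benzyloxy-6-ethyl-5-methyl-2-oxo-2H-pyran-3-yl)methyl]phenyl}-3-(tert-butyldimethylsilyloxy)-1-phenylpropan-1-one | CCc1oc(=O)c(Cc2c(OCc3ccccc3)cc(OCc3ccccc3)c(C(O[Si](C)(C)C(C)(C)C)CC(=O)c3ccccc3)c2Br)c(OCc2ccccc2)c1C
F2 | step 9 | (1S)-3-{4,6-bis(benzyloxy)-2-bromo-3-[(4-benzyloxy-6-ethyl-5-methyl-2-oxo-2H-pyran-3-yl)methyl]phenyl}-3-(tert-butyldimethylsilyloxy)-1-phenylpropan-1-ol (both C3 epimers) | CCc1oc(=O)c(Cc2c(OCc3ccccc3)cc(OCc3ccccc3)c(C(O[Si](C)(C)C(C)(C)C)C[C@H](O)c3ccccc3)c2Br)c(OCc2ccccc2)c1C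
F3 | step 9 | (2S)-5,7-bis(benzyloxy)-8-[(4-benzyloxy-6-ethyl-5-methyl-2-oxo-2H-pyran-3-yl)methyl]-4-(tert-butyldimethylsilyloxy)-2-phenylchroman (both C4 epimers) | CCc1oc(=O)c(Cc2c(OCc3ccccc3)cc(OCc3ccccc3)c3c2O[C@H](c2ccccc2)CC3O[Si](C)(C)C(C)(C)C)c(OCc2ccccc2)c1C
F4 | step 6 | 4-(benzyloxy)-3-[4,6-bis(benzyloxy)-2-bromo-3-iodobenzyl]-6-ethyl-5-methyl-2H-pyran-2-one | CCc1oc(=O)c(Cc2c(OCc3ccccc3)cc(OCc3ccccc3)c(I)c2Br)c(OCc2ccccc2)c1C
F5 | step 6 | 4-(benzyloxy)-3-[4,6-bis(benzyloxy)-2-bromo-3-vinylbenzyl]-6-ethyl-5-methyl-2H-pyran-2-one | CCc1oc(=O)c(Cc2c(OCc3ccccc3)cc(OCc3ccccc3)c(C=C)c2Br)c(OCc2ccccc2)c1C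
F6 | step 4 | [2-bromo-4,6-bis(benzyloxy)phenyl]methanol | OCc1c(Br)cc(OCc2ccccc2)cc1OCc1ccccc1
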